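- Start from temperature: the new flasks share one recipe and one time, 10 h, and run from 60 °C to 105 °C, so you want the curve of free monomer in each before you trust any guess.

| flask | free monomer | transfer agent | initiator | temperature | remark | time |
|---|---|---|---|---|---|---|
| noon | 11 mM | 0.22 mM | 4.1 mol% | 55 °C | run made earlier |  |
| spring | 44 mM | 0.22 mM | 4.1 mol% | 82 °C | run made earlier |  |
| dawn | 22 mM | 0.44 mM | 4.1 mol% | 55 °C | run made earlier |  |
| eta | 22 mM | 0.220 mM | 4.1 mol% | 60 °C |  | 10 h |
| delta | 22 mM | 0.220 mM | 4.1 mol% | 90 °C |  | 10 h |
| zeta | 22 mM | 0.220 mM | 4.1 mol% | 105 °C |  | 10 h |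
| gamma | 22 mM | 0.220 mM | 4.1 mol% | 75 °C |  | 10 h |

- noon (time / h: monomer in chains / %, free monomer / %): 2.50: 2.3, 98.5; 5.00: 6.1, 94.1; 8.00: 9.8, 89.0; 10.0: 13.1, 86.1
- spring (time / h: monomer in chains / %, free monomer / %): 0.250: 7.1, 92.5; 0.667: 22.6, 76.6; 1.33: 43.5, 54.4; 3.00: 74.8, 21.9
- dawn (time / h: monomer in chains / %, free monomer / %): 2.50: 4.8, 94.6; 5.00: 12.5, 86.2; 8.00: 21.6, 76.6; 10.0: 26.4, 70.0

(standard deviation of a reading: 0.5 percentage points)

* the flask with the highest amount of monomer in chains, in percent of the free monomer charged ("all alike" if they lie within 1.5 percentage points) (eta / delta / zeta / gamma / all alike)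
* final monomer in chains, as a percentage of the free monomer charged, in eta
* final monomer in chains, as a percentage of the free monomer charged, in delta
* final monomer in chains, as a percentage of the free monomer charged, in zeta
* final monomer in chains, as a percentage of the free monomer charged, in gamma



- Late in each run free monomer falls pseudo-first-order, and the last readings give slopes of 0.0178 /h in noon, 0.0416 /h in dawn and 0.545 /h in spring.
- My supposition is that each transfer agent stops one started chain, so the working share, the initiator loading less the transfer agent as fractions of the free monomer charged, is 3.10% in the new flasks, against 2.10% in noon, 2.10% in dawn and 3.60% in spring.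
- Taking the slope as proportional to share times charge, the new recipe reads 0.0615 /h from dawn at 55 °C and 0.235 /h from spring at 82 °C, which gives an activation energy of 48.1 kJ/mol; noon, at the temperature of dawn, reads 0.0525 /h, but I go on with dawn, whose charge of free monomer is that of the new flasks.
- Each curve then has a flat start, a lag of 1.43 h read from dawn and 0.178 h from spring, then a knee, then a straight fall, and eta falls at 0.0801 /h, leaving 50.4% free.
- With spring's lag, zeta falls at 0.631 /h and leaves 0.203%, while delta falls at 0.336 /h and leaves 3.70%, and gamma falls at 0.169 /h and leaves 19.0%.
- The balance falls short by 3.30% at the end of spring and 3.60% at the end of dawn, so I subtract the spring figure and commit to 46.3% chains in eta, 77.7% in gamma, 93.0% in delta and 96.5% in zeta, which puts zeta highest.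
- The forecast differs: it gives 33% for eta, 78% for gamma, 93% for delta and 90% for zeta, and picks delta, holding that at the hottest setting “side loss or a ceiling effect is possible but unseen”.
- The flasks give 40.9% in eta, 75.0% in gamma, 94.5% in delta and 99.0% in zeta, so the highest is zeta.

    free monomer + initiator → living end + monomer in chains (k = 0.0439 /M/s, Ea = 77.0 kJ/mol)
    living end + transfer agent → dead chain (kL = 0.867 /M/s, Ea = 68.0 kJ/mol)
    free monomer + living end → monomer in chains + living end, rate k3*[living end]*[free monomer] (k = 0.132 /M/s, Ea = 50.0 kJ/mol)
    initiator + monomer in chains → initiator + over-reaction product (k = 0.175 /M/s, Ea = 51.0 kJ/mol)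
    (constants at 90 °C)

- Living ends in zeta stand at 3.10% of the free monomer charged at 10.0 h, the working share reckoned above. The consumption of initiator is the main reason for zeta's chains: the run without it gives 0% instead of 99.0%. The falling level of transfer agent is a part of it, since the run that holds that level gives 40.8%.
- On the neighbour that leaves eta until 40.0 h, the same share and slope leave 4.55% free monomer, and the computed flask holds 6.37% free monomer with 85.6% in chains.

The runs are calculated with constants of no real substance; the scatter is artificial.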